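## Retrosynthetic overview

1. Locants used throughout: C1 is the tertiary carbinol carbon bearing CH2OBz, C2 the CHOH next to the CH2CH2 unit, C3 and C4 the CH2 groups, C5 the CHOBz, and C6 the CHOH between C5 and C1. The target is (1S,2R,5R,6S), and in its chair all four ring oxygens are equatorial and CH2OBz is axial.
2. Enabling feature: C2(O)–C1(O)–C6(O) is a dihydroxyacetone unit whose C2–O and C6–O bonds are cis on the cyclohexane ring. They can therefore be held in a temporary 1,3-dioxane ring (acetonide) with C1 as a ketone, which makes C5–O β to that ketone and C1(=O)–C6–C5(OH) an aldol retron.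
3. End game: target ⇐ acetonide hydrolysis ⇐ benzoylation of the primary alcohol ⇐ dihydroxylation of an exocyclic C1 methylene ⇐ Wittig reaction on the C1 ketone of the bridged bicycle.
4. Key disconnection: C5–C6, by intramolecular proline-catalysed aldol addition of (R)-3-(2,2-dimethyl-5-oxo-1,3-dioxan-4-yl)propanal. This builds the cyclohexane ring and sets C5 and C6 from the single centre C2.
5. Keto aldehyde ⇐ RAMP-hydrazone alkylation of 2,2-dimethyl-1,3-dioxan-5-one with 4-iodobut-1-ene, then double ozonolysis. Ring order: dioxane ring (bought), cyclohexane ring (step 4), dioxane ring removed (step 9).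

Key step: step 4

Assumption: the sense of induction in step 2 follows the standard SAMP/RAMP model. SAMP, 3-pentanone and propyl iodide give (S)-4-methyl-3-heptanone, which transposes to (S)-4-alkyl-dioxanones from SAMP and (R) from RAMP. If the opposite sense were found, SAMP would take the place of RAMP.

## Route

Step 1
Reactants: 1 2,2-dimethyl-1,3-dioxan-5-one; 2 (R)-1-amino-2-(methoxymethyl)pyrrolidine (RAMP)
Product: 3 (R)-N-(2,2-dimethyl-1,3-dioxan-5-ylidene)-2-(methoxymethyl)pyrrolidin-1-amine
Conditions: cyclohexane, reflux, Dean–Stark trap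
Reagents that add atoms: none
Why: Hydrazone formation from a ketone and an N,N-dialkylhydrazine is driven to completion by azeotropic removal of water under neutral conditions that leave the acetonide intact, and no stereocentre is formed because the ketone is symmetric.

Step 2
Reactants: 3 RAMP hydrazone; 4 4-iodobut-1-ene
Product: 6 (R)-N-[(4R)-4-(but-3-en-1-yl)-2,2-dimethyl-1,3-dioxan-5-ylidene]-2-(methoxymethyl)pyrrolidin-1-amine (C=N geometry of no consequence), via lithium azaenolate 5 (not isolated)
Conditions: tBuLi (1.1 equiv), THF, −78 °C; then 4 (1.3 equiv), −100 °C → rt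
Reagents that add atoms: none
Why: SAMP/RAMP hydrazone α-alkylation, in which the methoxy-chelated lithium azaenolate 5 is alkylated by the primary iodide in an SN2 reaction on the face left open by the pyrrolidine side arm, which sets C2 as (R).

Step 3
Reactants: 6 alkylated RAMP hydrazone
Product: 8 (R)-3-(2,2-dimethyl-5-oxo-1,3-dioxan-4-yl)propanal, via keto ozonide 7 (not isolated)
Conditions: O3, CH2Cl2, −78 °C; then Me2S, −78 °C → rt
Reagents that add atoms: ozone [O-][O+]=O
Why: Ozonolysis cleaves the hydrazone C=N bond (the standard non-epimerising oxidative removal of this auxiliary) and the terminal C=C bond in the same operation, and Me2S reduces ozonide 7, so the C1 ketone and the C5 aldehyde are unveiled together while the cold neutral medium leaves C2 and the acetonide untouched.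

Step 4
Reactants: 8 keto aldehyde
Product: 10 (1R,5S,6R)-6-hydroxy-3,3-dimethyl-2,4-dioxabicyclo[3.3.1]nonan-9-one, via proline enamine 9 (not isolated)
Conditions: (S)-proline (30 mol %), DMF (0.05 M), 4 °C → rt
Reagents that add atoms: none
Why: (S)-Proline condenses with the doubly α-oxygenated, very electrophilic C1 ketone to give the less substituted enamine 9 (C1=C6), in which allylic 1,3-strain against the pyrrolidine turns the C2 side chain axial on the dioxane ring and hangs the C5 aldehyde over C6; C6 then adds to C5 while the carboxylic acid protonates the aldehyde oxygen, and hydrolysis of the iminium ion releases 10 and the catalyst. The closest known reaction types are the proline-catalysed aldol addition of 2,2-dimethyl-1,3-dioxan-5-one to aldehydes and the amine-mediated α,α'-annulation of cyclohexanones carrying a 3-oxopropyl arm, which closes 2-hydroxybicyclo[3.3.1]nonan-9-ones. The cyclohexane ring closes in the 6-(enolendo)-exo-trig mode, with the dioxane ring becoming the second ring of a 2,4-dioxabicyclo[3.3.1]nonane. C6 is controlled by C2, because the three-atom arm reaches only the enamine face on which it stands, so C2–O and C6–O end up cis, and (S)-proline, which on its own makes the (S) α-centre from this ketone, is the matched catalyst. C5 is controlled by the hydrogen-bonded closed transition state, in which the aldehyde oxygen must lie gauche to C1 and therefore anti to the C6–O bond, giving the axial carbinol, that is the trans C5–O/C6–O pair of the target. The step needs enamine formation toward C6H2 and not toward C2 (secured by the lower substitution of C6), closure instead of oligomerisation (secured by dilution) and a stop at the aldol stage (secured because C2–H and C6–H become bridgehead hydrogens orthogonal to the C=O π system, which shuts off dehydration and epimerisation).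

Step 5
Reactants: 10 bicyclic ketol
Product: 11 (1R,5S,6R)-3,3-dimethyl-9-oxo-2,4-dioxabicyclo[3.3.1]nonan-6-yl benzoate
Conditions: BzCl (1.5 equiv), pyridine, DMAP (10 mol %), CH2Cl2, 0 °C → rt
Reagents that add atoms: benzoyl chloride O=C(Cl)c1ccccc1
Why: DMAP-catalysed O-acylation installs the C5 benzoate of the target and ends the retro-aldol pathway, and the usual E1cB loss of a β-acyloxy group cannot occur because it would need an enolate double bond at the C6 bridgehead (Bredt's rule).

Step 6
Reactants: 11 keto benzoate
Product: 12 (1R,5R,6R)-3,3-dimethyl-9-methylidene-2,4-dioxabicyclo[3.3.1]nonan-6-yl benzoate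
Conditions: Ph3PCH3Br (1.6 equiv), KN(SiMe3)2 (1.5 equiv), THF, 0 °C; then 11, −78 → 0 °C
Reagents that add atoms: methyltriphenylphosphonium bromide C[P+](c1ccccc1)(c1ccccc1)c1ccccc1.[Br-]
Why: Wittig methylenation, in which the inductively activated and effectively non-enolisable bridging ketone should react with the non-stabilised ylide well before the benzoate does, and no stereocentre is touched (the descriptor at the C6 bridgehead changes only through the priority rules).

Step 7
Reactants: 12 exocyclic alkene
Product: 13 (1R,5S,6R,9S)-9-hydroxy-9-(hydroxymethyl)-3,3-dimethyl-2,4-dioxabicyclo[3.3.1]nonan-6-yl benzoate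
Conditions: OsO4 (5 mol %), NMO (1.5 equiv), acetone–H2O 4:1, rt
Reagents that add atoms: N-methylmorpholine N-oxide C[N+]1([O-])CCOCC1; water O
Why: Upjohn dihydroxylation, in which both allylic C–H bonds lie in the alkene plane and both allylic C–O bonds point to the dioxane side, so OsO4 should add anti to the two oxygens (the empirical anti rule for osmylation of allylic ethers, here acting twice) from the carbocycle side, which the dioxane ring and its methyl groups do not cover, placing the C1 hydroxyl cis to C5–OBz and trans to C2–O and C6–O, that is (S) at C1.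

Step 8
Reactants: 13 diol
Product: 14 [(1R,5S,6R,9S)-6-(benzoyloxy)-9-hydroxy-3,3-dimethyl-2,4-dioxabicyclo[3.3.1]nonan-9-yl]methyl benzoate
Conditions: BzCl (1.2 equiv), pyridine, CH2Cl2, 0 °C
Reagents that add atoms: benzoyl chloride O=C(Cl)c1ccccc1
Why: Acylation only has to distinguish the primary hydroxyl from the one other free hydroxyl, the hindered tertiary C1–OH, which is inert to BzCl in pyridine at 0 °C without DMAP.

Step 9
Reactants: 14 dibenzoate acetonide
Product: 15 [(1S,2S,3R,6R)-3-(benzoyloxy)-1,2,6-trihydroxycyclohexyl]methyl benzoate, the target, (1S,2R,5R,6S) in the locants of the overview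
Conditions: AcOH–H2O 4:1, 40 °C
Reagents that add atoms: none
Why: Acid-catalysed acetal hydrolysis removes the strained bridging isopropylidene group under conditions too mild for ester hydrolysis, acyl migration or ionisation of the tertiary alcohol, and the freed cyclohexane relaxes to the chair with all four ring oxygens equatorial.

## Compound list

1 | 2,2-dimethyl-1,3-dioxan-5-one | CC1(C)OCC(=O)CO1 | starting material
2 | (R)-1-amino-2-(methoxymethyl)pyrrolidine (RAMP) | COC[C@H]1CCCN1N | starting material
3 | (R)-N-(2,2-dimethyl-1,3-dioxan-5-ylidene)-2-(methoxymethyl)pyrrolidin-1-amine | COC[C@H]1CCCN1N=C1COC(C)(C)OC1 | intermediate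
4 | 4-iodobut-1-ene | C=CCCI | starting material
5 | lithium azaenolate of 3 | COC[C@H]1CCCN1[N-]C1=COC(C)(C)OC1.[Li+] | intermediate
6 | (R)-N-[(4R)-4-(but-3-en-1-yl)-2,2-dimethyl-1,3-dioxan-5-ylidene]-2-(methoxymethyl)pyrrolidin-1-amine | COC[C@H]1CCCN1N=C1COC(C)(C)O[C@@H]1CCC=C | intermediate
7 | (R)-2,2-dimethyl-4-[2-(1,2,4-trioxolan-3-yl)ethyl]-1,3-dioxan-5-one (both epimers at the ozonide carbon) | O=C1COC(C)(C)O[C@@H]1CCC1OCOO1 | intermediate
8 | (R)-3-(2,2-dimethyl-5-oxo-1,3-dioxan-4-yl)propanal | O=C1COC(C)(C)O[C@@H]1CCC=O | intermediate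
9 | (S)-1-[(4R)-2,2-dimethyl-4-(3-oxopropyl)-4H-1,3-dioxin-5-yl]pyrrolidine-2-carboxylic acid | OC(=O)[C@@H]1CCCN1C1=COC(C)(C)O[C@@H]1CCC=O | intermediate
10 | (1R,5S,6R)-6-hydroxy-3,3-dimethyl-2,4-dioxabicyclo[3.3.1]nonan-9-one | O=C1[C@H]2CC[C@@H](O)[C@@H]1OC(C)(C)O2 | intermediate
11 | (1R,5S,6R)-3,3-dimethyl-9-oxo-2,4-dioxabicyclo[3.3.1]nonan-6-yl benzoate | O=C1[C@H]2CC[C@@H](OC(=O)c3ccccc3)[C@@H]1OC(C)(C)O2 | intermediate
12 | (1R,5R,6R)-3,3-dimethyl-9-methylidene-2,4-dioxabicyclo[3.3.1]nonan-6-yl benzoate | C=C1[C@H]2CC[C@@H](OC(=O)c3ccccc3)[C@@H]1OC(C)(C)O2 | intermediate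
13 | (1R,5S,6R,9S)-9-hydroxy-9-(hydroxymethyl)-3,3-dimethyl-2,4-dioxabicyclo[3.3.1]nonan-6-yl benzoate | OC[C@]1(O)[C@H]2CC[C@@H](OC(=O)c3ccccc3)[C@@H]1OC(C)(C)O2 | intermediate
14 | [(1R,5S,6R,9S)-6-(benzoyloxy)-9-hydroxy-3,3-dimethyl-2,4-dioxabicyclo[3.3.1]nonan-9-yl]methyl benzoate | O=C(OC[C@]1(O)[C@H]2CC[C@@H](OC(=O)c3ccccc3)[C@@H]1OC(C)(C)O2)c1ccccc1 | intermediate
15 | [(1S,2S,3R,6R)-3-(benzoyloxy)-1,2,6-trihydroxycyclohexyl]methyl benzoate | O=C(OC[C@]1(O)[C@H](O)CC[C@@H](OC(=O)c2ccccc2)[C@@H]1O)c1ccccc1 | target

Total step count: 9. Longest linear sequence: 9 steps.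

## Steps most likely to fail

**Step 4 (key aldol closure).**
- The closure is reversible, and the inner methyl group of the isopropylidene bridge forces the dioxane ring of the bicycle out of its chair, so retro-aldol may compete.
- An open transition state would attack the other aldehyde face.
- Enamine formation toward C2 would erode the enantiomeric purity.

The fallback sets out from 8 and comes back at 11, and C5 is no longer left to the aldol alone. The closure is run as before and both carbinols are collected. Compound 10 goes through step 5. The equatorial epimer (1R,5S,6S)-6-hydroxy-3,3-dimethyl-2,4-dioxabicyclo[3.3.1]nonan-9-one F1 is esterified with inversion under Mitsunobu conditions (PPh3, DIAD, benzoic acid, toluene, 0 °C → rt). The SN2 displacement should turn it into the same axial benzoate 11, and elimination toward C6 is again barred by the bridgehead.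

**Step 7 (dihydroxylation of the bicycle).** The axial benzoate crowds the carbocycle face, so osmylation may be slow or poorly face-selective. The fallback sets out from 12 and comes back at 15, and the temporary ring is removed before C1 is set.
- Hydrolysis of 12 (AcOH–H2O, 40 °C) should give (1R,2R,4R)-2,4-dihydroxy-3-methylidenecyclohexyl benzoate F2.
- In F2 both chair forms predict the same face. In the all-equatorial chair this is equatorial attack of OsO4 on a methylenecyclohexane, and in the flipped chair it is attack anti to both allylic hydroxyls.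
- Dihydroxylation (OsO4 cat., NMO) should give (1R,2S,3S,4R)-2,3,4-trihydroxy-3-(hydroxymethyl)cyclohexyl benzoate F3.
- Selective acylation of the primary hydroxyl of F3 (BzCl 1.0 equiv, 2,4,6-collidine, CH2Cl2, −40 °C) should give 15.

**Step 2 (alkylation).** The basic azaenolate may cause E2 elimination of the homoallylic iodide to butadiene, which would return 3 and stall conversion. The fallback sets out from 3 and comes back at 8, and C5 is brought in at the alcohol oxidation level with an electrophile that has no activated β-hydrogen.
- Azaenolate 5 is alkylated with commercial tert-butyl(3-iodopropoxy)dimethylsilane to the RAMP hydrazone of (R)-4-[3-(tert-butyldimethylsilyloxy)propyl]-2,2-dimethyl-1,3-dioxan-5-one F4.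
- Ozonolysis (O3, CH2Cl2, −78 °C) should free (R)-4-[3-(tert-butyldimethylsilyloxy)propyl]-2,2-dimethyl-1,3-dioxan-5-one F5.
- Desilylation (HF·pyridine, THF, 0 °C) should give (R)-4-(3-hydroxypropyl)-2,2-dimethyl-1,3-dioxan-5-one F6.
- Oxidation with Dess–Martin periodinane buffered with NaHCO3 should give 8.

## Further compounds

F1 | step 4 | (1R,5S,6S)-6-hydroxy-3,3-dimethyl-2,4-dioxabicyclo[3.3.1]nonan-9-one | O=C1[C@H]2CC[C@H](O)[C@@H]1OC(C)(C)O2
F2 | step 7 | (1R,2R,4R)-2,4-dihydroxy-3-methylidenecyclohexyl benzoate | C=C1[C@H](O)CC[C@@H](OC(=O)c2ccccc2)[C@@H]1O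
F3 | step 7 | (1R,2S,3S,4R)-2,3,4-trihydroxy-3-(hydroxymethyl)cyclohexyl benzoate | OC[C@]1(O)[C@H](O)CC[C@@H](OC(=O)c2ccccc2)[C@@H]1O
F4 | step 2 | RAMP hydrazone of (R)-4-[3-(tert-butyldimethylsilyloxy)propyl]-2,2-dimethyl-1,3-dioxan-5-one | COC[C@H]1CCCN1N=C1COC(C)(C)O[C@@H]1CCCO[Si](C)(C)C(C)(C)C
F5 | step 2 | (R)-4-[3-(tert-butyldimethylsilyloxy)propyl]-2,2-dimethyl-1,3-dioxan-5-one | O=C1COC(C)(C)O[C@@H]1CCCO[Si](C)(C)C(C)(C)C
F6 | step 2 | (R)-4-(3-hydroxypropyl)-2,2-dimethyl-1,3-dioxan-5-one | O=C1COC(C)(C)O[C@@H]1CCCO
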